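**Plan**

1. Retrosynthesis: the hydroperoxide is removed by a retro-ene reaction with singlet oxygen, the acetate is taken off, and the cyclopropane CH2 (both of its bonds) is excised, leaving a butenolide-fused cyclooctadienone.
2. Enabling feature: in the eight-membered ring the tetrasubstituted butenolide C=C is flanked by two sp3 ring carbons, and the next carbons outward (the C–OAc carbon and the cyclopropane CH beside CHMe) are 1,4-related across the CH2–CHMe bridge. Bonding these two (retro-Grob, chloride placed on the other cyclopropane CH) gives a cyclohexene cis-fused to a cyclobutane, which is a Diels–Alder retron.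
3. That cyclohexene is cut by a retro-[4+2] through two target bonds at once: cyclopropane CH (CHMe side)–cyclopropane CH (butenolide side), and C(OAc)–CH(side chain). The pieces are a bis-alkylidene lactone diene and a cyclobutanone enol silyl ether.
4. Forward order: butenolide ring (chloropalladative diyne cyclization; carbons from (R)-citronellal, formaldehyde and propiolic acid), then cyclohexene onto the cyclobutane ([4+2]), eight-membered ring (Grob ring expansion), ketone reduction, cyclopropane, acetate, ene reaction.
5. Stereochemistry: side-chain CHMe from (R)-citronellal; ring CHMe from enantioselective deprotonation of 3-methylcyclobutanone; CH(side chain) from the endo, anti-to-methyl cycloaddition (matched with the diene's allylic centre); carbinol by hydride attack anti to the side chain; cyclopropane by hydroxyl direction; (E)-alkene and OOH from the ene reaction.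

Key step: step 6

Remark: lithium (R,R)-bis(1-phenylethyl)amide is taken as the antipode of the chiral base that leads to the (R)-enol ether 11; if the sense of induction is the opposite, the (S,S)-amide is used.

**Route**

Step 1
Reactants: 1 (R)-citronellal
Product: 3 (3R)-3,7-dimethyloct-6-en-1-yne, via enol nonaflate 2 (not isolated)
Conditions: C4F9SO2F, t-BuN=P(pyrrolidin-1-yl)3, DMF, −30 °C → rt
Reagents that add atoms: none
Why: Nonaflation of the aldehyde enolate and elimination of nonaflate by the phosphazene base in the same pot (enol sulfonate formation–elimination) should turn CH2–CHO into C≡CH without loss of carbon, the non-enolisable β-stereocentre of citronellal becoming the propargylic centre.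

Step 2
Reactants: 3 (3R)-3,7-dimethyloct-6-en-1-yne
Product: 5 (4R)-4,8-dimethylnon-7-en-2-yn-1-ol, via lithium acetylide 4 (not isolated)
Conditions: n-BuLi, THF, −78 °C; (CH2O)n, −78 °C → rt
Reagents that add atoms: paraformaldehyde (source of formaldehyde), C=O
Why: Addition of the lithium acetylide to formaldehyde (acetylide hydroxymethylation) should install the future lactone CH2O carbon.

Step 3
Reactants: 5 (4R)-4,8-dimethylnon-7-en-2-yn-1-ol; 6 propiolic acid
Product: 7 (4R)-4,8-dimethylnon-7-en-2-yn-1-yl prop-2-ynoate
Conditions: DCC, DMAP (cat.), CH2Cl2, −20 → 0 °C
Reagents that add atoms: none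
Why: Steglich esterification at low temperature should join the two alkynes through the ester that becomes the lactone, catalytic DMAP and cold limiting conjugate addition to the propiolate.

Step 4
Reactants: 7 diyne ester
Product: 8 (3Z,4Z)-3-(chloromethylidene)-4-[(2R)-2,6-dimethylhept-5-en-1-ylidene]oxolan-2-one
Conditions: PdCl2(PhCN)2 (cat.), LiCl, AcOH, rt
Reagents that add atoms: lithium chloride, [Li+].[Cl-]
Why: Halopalladation-initiated diyne cyclization: anti-chloropalladation of the electron-poor ynoate puts chloride on the terminal carbon, the alkenyl–palladium adds syn across the tethered alkyne (5-exo-dig), and protonolysis of the new alkenyl–palladium bond by AcOH, favoured by excess chloride, should release the s-cis-locked diene with Cl and the side chain both pointing outward and return divalent palladium.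

Step 5
Reactants: 9 3-methylcyclobutan-1-one
Product: 11 (R)-triethyl[(3-methylcyclobut-1-en-1-yl)oxy]silane, via lithium enolate 10 (not isolated)
Conditions: lithium (R,R)-bis(1-phenylethyl)amide, Et3SiCl (in situ), THF, −100 °C
Reagents that add atoms: chlorotriethylsilane, CC[Si](CC)(CC)Cl
Why: Enantiotopos-selective deprotonation of the prochiral ketone by the C2-symmetric chiral lithium amide with in situ silyl trapping (asymmetric desymmetrisation) should give the (R)-enol silyl ether and so fix the methyl-bearing ring stereocentre of the target.

Step 6
Reactants: 8 chloro diene lactone; 11 (R)-enol silyl ether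
Product: 12 endo [4+2] cycloadduct
Conditions: 11 (excess), toluene, BHT, K2CO3, 80 °C, sealed tube
Reagents that add atoms: none
Why: The s-cis-locked diene of 8, made electron-poor by the lactone carbonyl on its C2 and by chlorine, and the strained, electron-rich enol ether 11 should react in a concerted, asynchronous inverse-electron-demand Diels–Alder reaction in which the nucleophilic enol-ether β-carbon bonds to the chloromethylidene carbon (β to the lactone C=O) and the silyloxy carbon bonds to the alkylidene carbon, which fixes the regiochemistry. The closest known reaction type is the [4+2] cycloaddition of 2-alkoxycarbonyl-1,3-dienes and 3,4-dialkylidene lactones with enol ethers. One ring is closed, the cyclohexene, by suprafacial [4+2] addition across the cyclobutene C=C, so the eight-membered ring of the target is now present in masked form, spanned by the cyclobutane bond. The ring fusion is cis by suprafacial addition, the diene approaches the cyclobutene face opposite its methyl group, and the endo transition state (small ring CH2/CHMe carbons under the diene, bulky OSiEt3 outside) places both outward diene substituents, Cl and the side chain, cis to the four-membered ring; this sets the side-chain-bearing carbon relative to the methyl-bearing carbon and puts Cl where the next step needs it. The allylic stereocentre of 8, held by A(1,3) strain with its hydrogen in the diene plane, shows the same diene face (that of its methyl group) to this approach, so the two chiral partners should be matched. The step needs endo and facial selectivity, secured by these steric elements, and must outrun dimerisation of 8, which the excess of 11 and the outward substituents on both diene termini should ensure.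

Step 7
Reactants: 12 endo [4+2] cycloadduct
Product: 14 butenolide-fused (Z)-cyclooctadienone, via cyclobutanolate 13 (not isolated)
Conditions: n-Bu4NF, THF, −40 → 0 °C; pH 7 buffer
Reagents that add atoms: none
Why: Fluoride should unmask the tertiary cyclobutanolate, whose ring-fusion C–C bond is antiperiplanar to the equatorial allylic C–Cl bond set cis to the four-membered ring, so a Grob fragmentation should break the strained cyclobutane bond and give the eight-membered ketone with a new (Z)-alkene (the two ring bonds are gauche in the reacting conformer); cold, brief, buffered handling protects the doubly activated CH beside the ketone.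

Step 8
Reactants: 14 butenolide-fused (Z)-cyclooctadienone
Product: 15 dienol
Conditions: NaBH4, CeCl3·7H2O, MeOH, −78 °C
Reagents that add atoms: none
Why: Luche reduction should deliver hydride 1,2 to the non-conjugated ketone without touching the butenolide, from the ring face opposite the adjacent branched side chain, placing the hydroxyl cis to the side chain as the target requires.

Step 9
Reactants: 15 dienol
Product: 17 deacetyl-acetoxycrenulide, via zinc alkoxide 16 (not isolated)
Conditions: Et2Zn, CH2I2, CH2Cl2, −10 °C → rt
Reagents that add atoms: diiodomethane, ICI
Why: Hydroxyl-directed Simmons–Smith cyclopropanation: the zinc alkoxide should deliver CH2 to the face of the cis ring alkene on which oxygen lies (also the face opposite the allylic methyl), giving the cis-fused cyclopropane, with coordination favouring this alkene over the remote trisubstituted one and the electron-poor butenolide alkene staying inert.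

Step 10
Reactants: 17 deacetyl-acetoxycrenulide
Product: 18 acetoxycrenulide
Conditions: Ac2O, pyridine, DMAP (cat.), CH2Cl2, rt
Reagents that add atoms: acetic anhydride, CC(=O)OC(C)=O
Why: DMAP-catalysed acetylation of the secondary alcohol with retention at carbon.

Step 11
Reactants: 18 acetoxycrenulide
Product: 19 target hydroperoxide
Conditions: O2, tetraphenylporphyrin (cat.), visible light, CH2Cl2, −20 °C
Reagents that add atoms: oxygen (as singlet oxygen), O=O
Why: Schenck ene reaction: singlet oxygen should add to the dimethyl-substituted carbon of the side-chain alkene with abstraction of an allylic CH2 hydrogen and shift of the double bond to the (E)-disubstituted position, giving the tertiary allylic hydroperoxide; the butenolide and vinylcyclopropane are not electron-rich enough to react, and the regioisomeric secondary hydroperoxide expected alongside is removed by chromatography.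

**Compound list**

1 | (R)-citronellal, (3R)-3,7-dimethyloct-6-enal | O=CC[C@H](C)CCC=C(C)C | starting material
2 | (3R)-3,7-dimethylocta-1,6-dien-1-yl nonafluorobutane-1-sulfonate (E/Z mixture) | FC(F)(F)C(F)(F)C(F)(F)C(F)(F)S(=O)(=O)OC=C[C@H](C)CCC=C(C)C | intermediate
3 | (3R)-3,7-dimethyloct-6-en-1-yne | C#C[C@H](C)CCC=C(C)C | intermediate
4 | lithium acetylide of 3 | [Li]C#C[C@H](C)CCC=C(C)C | intermediate
5 | (4R)-4,8-dimethylnon-7-en-2-yn-1-ol | OCC#C[C@H](C)CCC=C(C)C | intermediate
6 | propiolic acid (prop-2-ynoic acid) | C#CC(=O)O | starting material
7 | (4R)-4,8-dimethylnon-7-en-2-yn-1-yl prop-2-ynoate | C#CC(=O)OCC#C[C@H](C)CCC=C(C)C | intermediate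
8 | (3Z,4Z)-3-(chloromethylidene)-4-[(2R)-2,6-dimethylhept-5-en-1-ylidene]oxolan-2-one | Cl/C=C1\C(=O)OC/C1=C\[C@H](C)CCC=C(C)C | intermediate
9 | 3-methylcyclobutan-1-one | CC1CC(=O)C1 | starting material
10 | lithium enolate of 9 (R-configured at the methyl carbon) | [Li]OC1=C[C@H](C)C1 | intermediate
11 | (R)-triethyl[(3-methylcyclobut-1-en-1-yl)oxy]silane | CC[Si](CC)(CC)OC1=C[C@H](C)C1 | intermediate
12 | endo cycloadduct: butenolide-fused cyclohexene cis-fused to a cyclobutane; Et3SiO on the ring-fusion carbon bonded to the side-chain CH; Cl on the allylic CH bonded to the other ring-fusion CH; Cl, side chain and the cyclobutane CH2/CHMe carbons on one face of the cyclohexene; cyclobutane methyl on the face opposite the two new bonds | CC[Si](CC)(CC)O[C@@]12C[C@@H](C)[C@@H]1[C@H](Cl)C3=C(COC3=O)[C@@H]2[C@H](C)CCC=C(C)C | intermediate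
13 | tetrabutylammonium cyclobutanolate from desilylation of 12 | CCCC[N+](CCCC)(CCCC)CCCC.[O-][C@@]12C[C@@H](C)[C@@H]1[C@H](Cl)C3=C(COC3=O)[C@@H]2[C@H](C)CCC=C(C)C | intermediate
14 | butenolide-fused (Z)-cyclooctadienone (ring order: C=O, CH2, CHMe, cis-CH=CH, butenolide C=C, CH bearing the (R)-6-methylhept-5-en-2-yl chain); methyl and side chain trans | O=C1C[C@@H](C)/C=C\C2=C(COC2=O)[C@@H]1[C@H](C)CCC=C(C)C | intermediate
15 | dienol: 14 with the ketone reduced; OH cis to the side chain, trans to the methyl | O[C@@H]1C[C@@H](C)/C=C\C2=C(COC2=O)[C@@H]1[C@H](C)CCC=C(C)C | intermediate
16 | ethylzinc alkoxide of 15 | CC[Zn]O[C@@H]1C[C@@H](C)/C=C\C2=C(COC2=O)[C@@H]1[C@H](C)CCC=C(C)C | intermediate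
17 | deacetyl-acetoxycrenulide: 15 with the cis ring alkene converted to a cis-fused cyclopropane whose CH2 lies on the OH face | O[C@@H]1C[C@@H](C)[C@@H]2C[C@@H]2C2=C(COC2=O)[C@@H]1[C@H](C)CCC=C(C)C | intermediate
18 | acetoxycrenulide (acetate of 17) | CC(=O)O[C@@H]1C[C@@H](C)[C@@H]2C[C@@H]2C2=C(COC2=O)[C@@H]1[C@H](C)CCC=C(C)C | intermediate
19 | CNP0205234.1: acetoxycrenulide carrying the (E)-allylic tertiary hydroperoxide in the side chain | CC(=O)O[C@@H]1C[C@@H](C)[C@@H]2C[C@@H]2C2=C(COC2=O)[C@@H]1[C@H](C)C/C=C/C(C)(C)OO | target

**Step count and risks**

Total steps: 11. Longest linear sequence: 10 (steps 1–4 and 6–11, from (R)-citronellal).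

The three steps most likely to fail are steps 6, 7 and 4.

Step 6 (key cycloaddition). The thermal [4+2] may be too slow, so that the diene dimerises or the enol ether is lost, or the endo and facial preference may be poor. The fallback changes the two-carbon partner to an enamine and sets out from ketone 9 and diene 8. Condensation of 9 with (S)-2-(methoxymethyl)pyrrolidine over molecular sieves should give the enamine F1, whose two methyl-epimeric forms interconvert through the iminium ion. The more nucleophilic enamine should add to 8 at room temperature in a stepwise Michael/Mannich [4+2] annulation to give the amino cycloadduct F2. On warming in acetonitrile the amine lone pair should trigger the same ring expansion (aza-Grob fragmentation) to the iminium chloride F3. Aqueous NaHCO3 should hydrolyse F3 to dienone 14, where the route is rejoined. The antipode of the amine is used if it proves to be the matched one.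

Step 7 (Grob ring expansion). The basic fluoride medium may epimerise the CH between the new ketone and the butenolide, move the double bonds, or cause E2 loss of HCl instead of fragmentation. The fallback pulls on the leaving group instead of pushing from an alkoxide and sets out from 12. HF·pyridine in THF should give the free cyclobutanol F4. AgOTf with 2,6-di-tert-butyl-4-methylpyridine in CH2Cl2 at −40 °C should then ionise the allylic chloride and trigger the heterolytic fragmentation without base, returning to the route at dienone 14.

Step 4 (chloropalladative cyclization). Chloropalladation may start at the wrong alkyne, or the alkenyl–palladium intermediate may not be protonated cleanly. The fallback starts the carbopalladation from a defined carbon–iodine bond and sets out from alcohol 5 and propiolic acid 6. Anti addition of ICl to 6 should give (E)-3-chloro-2-iodoprop-2-enoic acid F5, which is esterified with 5 (DCC, DMAP) to the iodoacrylate ester F6. Pd(PPh3)4 and HCO2Na in DMF should then bring about oxidative addition into the C–I bond, 5-exo-dig syn-carbopalladation of the alkyne and hydride capture (reductive Heck cyclization). This should give diene 8 with the same geometry, where the route is rejoined.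

Further compounds
F1 | step 6 | enamine of 9 with (S)-2-(methoxymethyl)pyrrolidine | COC[C@@H]1CCCN1C2=C[C@H](C)C2
F2 | step 6 | amino cycloadduct (aminopyrrolidinyl analogue of 12) | COC[C@@H]1CCCN1[C@@]23C[C@@H](C)[C@@H]2[C@H](Cl)C4=C(COC4=O)[C@@H]3[C@H](C)CCC=C(C)C
F3 | step 6 | ring-expanded iminium chloride | COC[C@@H]1CCC[N+]1=C2C[C@@H](C)/C=C\C3=C(COC3=O)[C@@H]2[C@H](C)CCC=C(C)C.[Cl-]
F4 | step 7 | free cyclobutanol (desilylated 12) | O[C@@]12C[C@@H](C)[C@@H]1[C@H](Cl)C3=C(COC3=O)[C@@H]2[C@H](C)CCC=C(C)C
F5 | step 4 | (E)-3-chloro-2-iodoprop-2-enoic acid | Cl/C=C(I)\C(=O)O
F6 | step 4 | (4R)-4,8-dimethylnon-7-en-2-yn-1-yl (E)-3-chloro-2-iodoprop-2-enoate | Cl/C=C(I)\C(=O)OCC#C[C@H](C)CCC=C(C)C
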